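The earlier runs and the new flask are calculated on assumed constants; the scatter is artificial.

Start from the target: free catalyst makes it from substrate, and substrate then takes it on into side product.

| flask | substrate | other conformer | free catalyst | impurity | remark | time |
|---|---|---|---|---|---|---|
| south-west | 0.50 M | 0.10 equiv | 0.7 mol% | 0.76 mM | run made earlier |  |
| north | 0.50 M | 0.10 equiv | 1.1 mol% | 0.76 mM | run made earlier |  |
| flask | 0.50 M | 0.100 equiv | 0.5 mol% | 0.76 mM |  | 15 d |

| run | time / d | isomer of the product / % | target / % |
|---|---|---|---|
| south-west | 4.00 | 47.7 | 9.4 |
| south-west | 8.00 | 47.9 | 11.3 |
| south-west | 10.0 | 50.4 | 13.5 |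
| south-west | 15.0 | 50.3 | 11.2 |
| south-west | 20.0 | 49.6 | 9.8 |
| north | 4.00 | 39.9 | 19.2 |
| north | 8.00 | 39.9 | 17.0 |
| north | 10.0 | 42.6 | 16.2 |
| north | 15.0 | 40.5 | 16.6 |
| north | 20.0 | 40.9 | 19.1 |

(standard deviation of a reading: 1 percentage point)
* share of isomer of the product in isomer of the product plus target at 8.0 min
* share of isomer of the product in isomer of the product plus target at 8.0 h
* share of isomer of the product in isomer of the product plus target at 15 d
- a species is counted by the substrate in it: one side product counts as two
- reactions considered so far: substrate <-> other conformer; substrate + free catalyst -> free catalyst + target; free catalyst + other conformer -> free catalyst + isomer of the product; free catalyst + impurity -> spent catalyst; substrate <-> dormant form; substrate + target -> side product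

First ask how much catalyst works. Impurity removes free catalyst one for one, so subtract it: working catalyst is 2.74 mM in the south-west run, 4.74 mM in the north run and 1.74 mM in the flask.

Next ask where target stops. Its making and its consumption both carry substrate as a factor, so they balance at a target concentration proportional to working catalyst, a quasi-steady state. Call target concentration over working catalyst the holding factor. The mean target readings are 11.0% in the south-west run and 17.6% in the north run, so the holding factor reads 22.2 and 20.4. Take the south-west value, the nearer one: the flask should hold 7.01% target.

Then ask for the isomer of the product. Its means are 49.2% and 40.8%. A straight line in working catalyst gives 53.4% in the flask, so my share at 15 d is 88.4%. The readings begin at 4.00 d, so they do not show the two earlier shares.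

The forecast gives 82%, 81% and 88%, and says its “early values rest on assumed timescales”.

The flask gives 80.1%, 81.1% and 88.4%.

    substrate ⇌ other conformer (K = 0.240, k = 1.00 × 10⁻⁵ /s)
    substrate + free catalyst → free catalyst + target (k = 0.00210 /M/s)
    free catalyst + other conformer → free catalyst + isomer of the product (k = 0.0860 /M/s)
    free catalyst + impurity → spent catalyst (k = 0.920 /M/s)
    substrate ⇌ dormant form (K = 2.60, k = 3.70 × 10⁻⁶ /s)
    substrate + target → side product (k = 8.50 × 10⁻⁵ /M/s)

In the flask, half of the turnover up to 15 d to target and to isomer of the product was done by 0.578 d and 0.522 d; substrate stood at 10.3% and target at 7.01% by 1.50 d, and at 15.0 d target stood at 7.40%. The forecast's high end for the flask is 91%; a neighbour flask with 0.0019 M impurity has 0.600 mM working catalyst, so the holding factor gives 2.42% target, and it held 2.68%. The share in that neighbour flask at 15 d stood above that high end, at 96.0%.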